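Ring B of the target (C5–C10) is a cross-conjugated dienone in which the C8 ketone faces, across the ring, a fully substituted C5 that bears a methyl group. Such a ring is the dearomatised form of a 4-methylphenol that has been C-alkylated at its methyl-bearing carbon. The route therefore cuts the C4–C5 bond. A phenoxide whose C10 side chain carries a C1 silyl ether and a C4 mesylate attacks through C5, and this one operation closes ring A, creates the quaternary centre and leaves the dienone. Precursor 17 is that phenol with C1, C4 and C11 already set. Its C12 carboxyl is a free acid, which shields C11 from base, and is methylated in the same flask.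

Key step: step 14

Remarks on the chemistry (assumptions and design choices):
- Atom numbers C1–C12 are those of the target: ring A = C1, C2, C3, C4, C5, C10; ring B = C5–C10; C11/C12 = the propanoate carbons.
- Stereochemical check: the (R)-lactone gives 4R in 17, which is (1R,4R,11S). Inversion at C4 in the ring closure gives (1R,4S,5S,11S) in 20 and in the target. No structure needed correction.
- C12 is carried as the free acid up to and through the ring closure. A methyl 2-(2-hydroxyaryl)propanoate would, as its phenoxide, close to a 3-methylbenzofuran-2-one, whose C–H is acidic enough to erase C11. A carboxylate neither lactonises nor enolises.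
- The ruthenium–BINAP hydrogenation is run on the free acrylic acid, the substrate class that this catalyst needs.
- Phenol and carboxyl are masked as benzyl ether and benzyl ester while the C4 hydroxyl is mesylated. Both are released together by hydrogenolysis.
- Methyl 2-(tributylstannyl)acrylate is made in step 7 and not assumed to be purchasable.

Step 1
Reactants: 1 3-bromo-4-methylphenol
Product: 2 4-(benzyloxy)-2-bromo-1-methylbenzene
Conditions: BnBr, K2CO3, acetone, reflux
Reagents that add atoms: benzyl bromide, BrCc1ccccc1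
Why: Williamson ether synthesis on the phenoxide masks the acidic hydroxyl group before the organolithium step with a group that later leaves under neutral hydrogenolysis.

Step 2
Reactants: 2 4-(benzyloxy)-2-bromo-1-methylbenzene; 3 (R)-γ-valerolactone
Product: 5 (4R)-1-[5-(benzyloxy)-2-methylphenyl]-4-hydroxypentan-1-one, via aryllithium 4 (not isolated)
Conditions: n-BuLi, THF, −78 °C; then cannulation into 3, THF, −78 °C; aq. NH4Cl
Reagents that add atoms: none
Why: Bromine–lithium exchange followed by acyl addition of the aryllithium to the lactone should stop after one addition because the lithium lactolate persists at −78 °C, and the C4 stereocentre is carried over unchanged from 3.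

Step 3
Reactants: 5 (4R)-1-[5-(benzyloxy)-2-methylphenyl]-4-hydroxypentan-1-one
Product: 6 (2R)-5-[5-(benzyloxy)-2-methylphenyl]-5-oxopentan-2-yl acetate
Conditions: Ac2O, pyridine, DMAP (cat.), CH2Cl2, 0 °C → rt
Reagents that add atoms: acetic anhydride, CC(=O)OC(C)=O
Why: DMAP-catalysed acetylation traps the open-chain C4 alcohol as an ester that tolerates borane, silylation, iodination and Stille coupling and is shed for free in the later saponification.

Step 4
Reactants: 6 (2R)-5-[5-(benzyloxy)-2-methylphenyl]-5-oxopentan-2-yl acetate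
Product: 7 (2R,5R)-5-[5-(benzyloxy)-2-methylphenyl]-5-hydroxypentan-2-yl acetate
Conditions: (S)-Me-CBS oxazaborolidine (10 mol %), BH3·SMe2, THF, −20 °C; MeOH quench
Reagents that add atoms: none
Why: Corey–Bakshi–Shibata reduction of the aryl alkyl ketone, in which the (S)-oxazaborolidine (aryl as the large group) should deliver hydride to the face that gives the (R)-carbinol at C1, with catalyst control overriding the remote C4 centre and the acetate untouched at low temperature.

Step 5
Reactants: 7 (2R,5R)-5-[5-(benzyloxy)-2-methylphenyl]-5-hydroxypentan-2-yl acetate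
Product: 8 (2R,5R)-5-[5-(benzyloxy)-2-methylphenyl]-5-(tert-butyldimethylsilyloxy)pentan-2-yl acetate
Conditions: TBSOTf, 2,6-lutidine, CH2Cl2, −78 → 0 °C
Reagents that add atoms: tert-butyldimethylsilyl triflate, CC(C)(C)[Si](C)(C)OS(=O)(=O)C(F)(F)F
Why: Silylation with the silyl triflate and a hindered pyridine base protects the crowded benzylic C1 alcohol with retention, since only the O–H bond reacts.

Step 6
Reactants: 8 (2R,5R)-5-[5-(benzyloxy)-2-methylphenyl]-5-(tert-butyldimethylsilyloxy)pentan-2-yl acetate
Product: 9 (2R,5R)-5-[5-(benzyloxy)-4-iodo-2-methylphenyl]-5-(tert-butyldimethylsilyloxy)pentan-2-yl acetate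
Conditions: N-iodosuccinimide, TFA (10 mol %), MeCN, 0 °C → rt, dark
Reagents that add atoms: N-iodosuccinimide, O=C1CCC(=O)N1I
Why: Electrophilic aromatic iodination should enter at C7, which is ortho to the benzyloxy group and para to the C10 alkyl group, whereas the other ortho position C9 is shielded by the branched C10 substituent and the para position is blocked by the methyl group.

Step 7
Reactants: 10 methyl propiolate
Product: 11 methyl 2-(tributylstannyl)prop-2-enoate
Conditions: Bu3SnH, Pd(PPh3)4 (2 mol %), THF, 0 °C → rt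
Reagents that add atoms: tributyltin hydride, CCCC[SnH](CCCC)CCCC
Why: Palladium-catalysed hydrostannation of an alkynoate adds Sn–H syn across the triple bond with tin on the carbon next to the ester, which gives the α-stannyl acrylate as the main regioisomer.

Step 8
Reactants: 9 (2R,5R)-5-[5-(benzyloxy)-4-iodo-2-methylphenyl]-5-(tert-butyldimethylsilyloxy)pentan-2-yl acetate; 11 methyl 2-(tributylstannyl)prop-2-enoate
Product: 12 methyl 2-{4-[(1R,4R)-4-acetoxy-1-(tert-butyldimethylsilyloxy)pentyl]-2-(benzyloxy)-5-methylphenyl}prop-2-enoate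
Conditions: Pd(PPh3)4 (5 mol %), CuI (20 mol %), DMF, rt → 50 °C
Reagents that add atoms: none
Why: Stille coupling with CuI as co-catalyst joins C7 to the α-carbon of the acrylate under neutral conditions that leave the acetate, the silyl ether and the benzyl ether alone.

Step 9
Reactants: 12 methyl 2-{4-[(1R,4R)-4-acetoxy-1-(tert-butyldimethylsilyloxy)pentyl]-2-(benzyloxy)-5-methylphenyl}prop-2-enoate
Product: 13 2-{2-(benzyloxy)-4-[(1R,4R)-1-(tert-butyldimethylsilyloxy)-4-hydroxypentyl]-5-methylphenyl}prop-2-enoic acid
Conditions: LiOH, THF–H2O (3:1), rt → 40 °C; then 1 M HCl to pH 4, 0 °C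
Reagents that add atoms: lithium hydroxide, [Li+].[OH-]
Why: Saponification cleaves the methyl ester and the C4 acetate in one operation, and the acrylate, once it is a carboxylate, is no longer a good Michael acceptor for hydroxide.

Step 10
Reactants: 13 2-{2-(benzyloxy)-4-[(1R,4R)-1-(tert-butyldimethylsilyloxy)-4-hydroxypentyl]-5-methylphenyl}prop-2-enoic acid
Product: 14 (2S)-2-{2-(benzyloxy)-4-[(1R,4R)-1-(tert-butyldimethylsilyloxy)-4-hydroxypentyl]-5-methylphenyl}propanoic acid
Conditions: Ru(OAc)2[(S)-BINAP] (1 mol %), H2 (100 atm), MeOH, 15 °C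
Reagents that add atoms: none
Why: Noyori asymmetric hydrogenation of a 2-arylacrylic acid, in which the carboxylate binds ruthenium and the (S)-BINAP complex should add hydrogen to the face that gives the (S)-2-arylpropanoic acid at C11, as in the naproxen class; any minor C11 epimer would be a diastereomer and separable.

Step 11
Reactants: 14 (2S)-2-{2-(benzyloxy)-4-[(1R,4R)-1-(tert-butyldimethylsilyloxy)-4-hydroxypentyl]-5-methylphenyl}propanoic acid
Product: 15 benzyl (2S)-2-{2-(benzyloxy)-4-[(1R,4R)-1-(tert-butyldimethylsilyloxy)-4-hydroxypentyl]-5-methylphenyl}propanoate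
Conditions: BnBr, KHCO3, DMF, rt
Reagents that add atoms: benzyl bromide, BrCc1ccccc1
Why: SN2 O-alkylation of the carboxylate with a bicarbonate base is too mild to enolise C11 or to alkylate the C4 alcohol, and it removes the acid that would otherwise form a mixed anhydride in the mesylation.

Step 12
Reactants: 15 benzyl (2S)-2-{2-(benzyloxy)-4-[(1R,4R)-1-(tert-butyldimethylsilyloxy)-4-hydroxypentyl]-5-methylphenyl}propanoate
Product: 16 benzyl (2S)-2-{2-(benzyloxy)-4-[(1R,4R)-1-(tert-butyldimethylsilyloxy)-4-(methanesulfonyloxy)pentyl]-5-methylphenyl}propanoate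
Conditions: MsCl, Et3N, CH2Cl2, −10 → 0 °C
Reagents that add atoms: methanesulfonyl chloride, CS(=O)(=O)Cl
Why: Sulfonylation of the only free hydroxyl group forms the O–S bond with retention at C4, while the phenol and the carboxyl are still masked.

Step 13
Reactants: 16 benzyl (2S)-2-{2-(benzyloxy)-4-[(1R,4R)-1-(tert-butyldimethylsilyloxy)-4-(methanesulfonyloxy)pentyl]-5-methylphenyl}propanoate
Product: 17 (2S)-2-{4-[(1R,4R)-1-(tert-butyldimethylsilyloxy)-4-(methanesulfonyloxy)pentyl]-2-hydroxy-5-methylphenyl}propanoic acid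
Conditions: H2 (1 atm), Pd/C (10 %), EtOAc, rt; used without storage
Reagents that add atoms: none
Why: Catalytic hydrogenolysis removes the benzyl ether and the benzyl ester together under neutral conditions that should spare the alkyl mesylate, the C11 centre and the benzylic silyl ether, which sits meta to the oxygen and next to an ortho methyl group.

Step 14
Reactants: 17 (2S)-2-{4-[(1R,4R)-1-(tert-butyldimethylsilyloxy)-4-(methanesulfonyloxy)pentyl]-2-hydroxy-5-methylphenyl}propanoic acid
Product: 20 methyl (2S)-2-[(5R,8S,8aS)-5-(tert-butyldimethylsilyloxy)-8,8a-dimethyl-3-oxo-3,5,6,7,8,8a-hexahydronaphthalen-2-yl]propanoate, via dipotassium phenoxide carboxylate 18 (not isolated), via potassium dienone carboxylate 19 (not isolated)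
Conditions: KOtBu (2.0 equiv), t-BuOH–THF (4:1, 0.01 M), 25 → 60 °C; then MeI, DMF, 25 °C
Reagents that add atoms: iodomethane, CI
Why: Two equivalents of base give the phenoxide carboxylate 18, whose ring attacks with its para carbon C5 on the C4 mesylate in an intramolecular SN2 displacement with inversion (4R to 4S), and the methyl group on C5 leaves no proton to lose, so the product stays as the dienone of ring B. The closest known reaction type is the base-mediated intramolecular para C-alkylation of phenoxides (alkylative dearomatisation) that gives fused 4,4-disubstituted cyclohexa-2,5-dienones. Ring A closes in a 6-exo-tet mode. The new quaternary centre C5 is controlled by C1 and C4 through a chair-shaped transition state that keeps the methyl group on C4 equatorial and turns the C1–O bond out of the arene plane (pseudoaxial, no A(1,3) clash with C9–H), which should push the methyl group on C5 to the face that already holds the C1 oxygen and the C4 methyl (5S). The step needs attack at C5 and not at C9, and substitution and not E2 loss of the mesylate: the oxygen cannot reach C4 because the chain is attached meta to it, C9 is the more crowded site between the solvated oxygen and the branched chain, a potassium phenoxide in hydrogen-bonding t-BuOH reacts preferentially at the remote para carbon, and with exactly two equivalents no base stronger than phenoxide or carboxylate is present. The C12 carboxylate cannot lactonise or enolise, so C11 is safe, and its O-methylation with iodomethane in the same flask gives 20.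

Step 15
Reactants: 20 methyl (2S)-2-[(5R,8S,8aS)-5-(tert-butyldimethylsilyloxy)-8,8a-dimethyl-3-oxo-3,5,6,7,8,8a-hexahydronaphthalen-2-yl]propanoate
Product: 21 methyl (2S)-2-[(5R,8S,8aS)-5-hydroxy-8,8a-dimethyl-3-oxo-3,5,6,7,8,8a-hexahydronaphthalen-2-yl]propanoate
Conditions: HF·pyridine, pyridine, THF, 0 °C → rt
Reagents that add atoms: none
Why: Fluoride-mediated desilylation in a pyridine-buffered medium cleaves the Si–O bond without the basicity that could enolise C11 and without the acid strength needed for a dienone–phenol rearrangement.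

Step 16
Reactants: 21 methyl (2S)-2-[(5R,8S,8aS)-5-hydroxy-8,8a-dimethyl-3-oxo-3,5,6,7,8,8a-hexahydronaphthalen-2-yl]propanoate; 22 angelic acid
Product: 24 methyl (2S)-2-[(5R,8S,8aS)-8,8a-dimethyl-5-{[(2Z)-2-methylbut-2-enoyl]oxy}-3-oxo-3,5,6,7,8,8a-hexahydronaphthalen-2-yl]propanoate (target), via angelic 2,4,6-trichlorobenzoic anhydride 23 (not isolated)
Conditions: 22, 2,4,6-trichlorobenzoyl chloride, Et3N, toluene, rt; then 21, toluene, 75 °C (no DMAP)
Reagents that add atoms: none
Why: Yamaguchi esterification through the mixed anhydride, in which the C1 alcohol attacks the less hindered angeloyl carbonyl with retention at C1, and leaving out the nucleophilic pyridine catalyst avoids the addition–elimination pathway that turns angelates into tiglates, so the Z alkene should survive.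

Compound list
1 | 3-bromo-4-methylphenol | Cc1ccc(O)cc1Br | starting material
2 | 4-(benzyloxy)-2-bromo-1-methylbenzene | Cc1ccc(OCc2ccccc2)cc1Br | intermediate
3 | (R)-γ-valerolactone | C[C@@H]1CCC(=O)O1 | starting material
4 | [5-(benzyloxy)-2-methylphenyl]lithium | [Li]c1cc(OCc2ccccc2)ccc1C | intermediate (not isolated)
5 | (4R)-1-[5-(benzyloxy)-2-methylphenyl]-4-hydroxypentan-1-one | O=C(c1cc(OCc2ccccc2)ccc1C)CC[C@@H](C)O | intermediate
6 | (2R)-5-[5-(benzyloxy)-2-methylphenyl]-5-oxopentan-2-yl acetate | O=C(c1cc(OCc2ccccc2)ccc1C)CC[C@@H](C)OC(C)=O | intermediate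
7 | (2R,5R)-5-[5-(benzyloxy)-2-methylphenyl]-5-hydroxypentan-2-yl acetate | O[C@@H](c1cc(OCc2ccccc2)ccc1C)CC[C@@H](C)OC(C)=O | intermediate
8 | (2R,5R)-5-[5-(benzyloxy)-2-methylphenyl]-5-(tert-butyldimethylsilyloxy)pentan-2-yl acetate | CC(C)(C)[Si](C)(C)O[C@@H](c1cc(OCc2ccccc2)ccc1C)CC[C@@H](C)OC(C)=O | intermediate
9 | (2R,5R)-5-[5-(benzyloxy)-4-iodo-2-methylphenyl]-5-(tert-butyldimethylsilyloxy)pentan-2-yl acetate | CC(C)(C)[Si](C)(C)O[C@@H](c1cc(OCc2ccccc2)c(I)cc1C)CC[C@@H](C)OC(C)=O | intermediate
10 | methyl propiolate | C#CC(=O)OC | starting material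
11 | methyl 2-(tributylstannyl)prop-2-enoate | C=C(C(=O)OC)[Sn](CCCC)(CCCC)CCCC | intermediate
12 | methyl 2-{4-[(1R,4R)-4-acetoxy-1-(tert-butyldimethylsilyloxy)pentyl]-2-(benzyloxy)-5-methylphenyl}prop-2-enoate | CC(C)(C)[Si](C)(C)O[C@@H](c1cc(OCc2ccccc2)c(C(=C)C(=O)OC)cc1C)CC[C@@H](C)OC(C)=O | intermediate
13 | 2-{2-(benzyloxy)-4-[(1R,4R)-1-(tert-butyldimethylsilyloxy)-4-hydroxypentyl]-5-methylphenyl}prop-2-enoic acid | CC(C)(C)[Si](C)(C)O[C@@H](c1cc(OCc2ccccc2)c(C(=C)C(=O)O)cc1C)CC[C@@H](C)O | intermediate
14 | (2S)-2-{2-(benzyloxy)-4-[(1R,4R)-1-(tert-butyldimethylsilyloxy)-4-hydroxypentyl]-5-methylphenyl}propanoic acid | CC(C)(C)[Si](C)(C)O[C@@H](c1cc(OCc2ccccc2)c([C@H](C)C(=O)O)cc1C)CC[C@@H](C)O | intermediate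
15 | benzyl (2S)-2-{2-(benzyloxy)-4-[(1R,4R)-1-(tert-butyldimethylsilyloxy)-4-hydroxypentyl]-5-methylphenyl}propanoate | CC(C)(C)[Si](C)(C)O[C@@H](c1cc(OCc2ccccc2)c([C@H](C)C(=O)OCc2ccccc2)cc1C)CC[C@@H](C)O | intermediate
16 | benzyl (2S)-2-{2-(benzyloxy)-4-[(1R,4R)-1-(tert-butyldimethylsilyloxy)-4-(methanesulfonyloxy)pentyl]-5-methylphenyl}propanoate | CC(C)(C)[Si](C)(C)O[C@@H](c1cc(OCc2ccccc2)c([C@H](C)C(=O)OCc2ccccc2)cc1C)CC[C@@H](C)OS(C)(=O)=O | intermediate
17 | (2S)-2-{4-[(1R,4R)-1-(tert-butyldimethylsilyloxy)-4-(methanesulfonyloxy)pentyl]-2-hydroxy-5-methylphenyl}propanoic acid (precursor of the key step) | CC(C)(C)[Si](C)(C)O[C@@H](c1cc(O)c([C@H](C)C(=O)O)cc1C)CC[C@@H](C)OS(C)(=O)=O | intermediate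
18 | dipotassium phenoxide carboxylate of 17 | CC(C)(C)[Si](C)(C)O[C@@H](c1cc([O-])c([C@H](C)C(=O)[O-])cc1C)CC[C@@H](C)OS(C)(=O)=O.[K+].[K+] | intermediate (not isolated)
19 | potassium (2S)-2-[(5R,8S,8aS)-5-(tert-butyldimethylsilyloxy)-8,8a-dimethyl-3-oxo-3,5,6,7,8,8a-hexahydronaphthalen-2-yl]propanoate | CC(C)(C)[Si](C)(C)O[C@@H]1CC[C@H](C)[C@@]2(C)C=C([C@H](C)C(=O)[O-])C(=O)C=C12.[K+] | intermediate (not isolated)
20 | methyl (2S)-2-[(5R,8S,8aS)-5-(tert-butyldimethylsilyloxy)-8,8a-dimethyl-3-oxo-3,5,6,7,8,8a-hexahydronaphthalen-2-yl]propanoate (1R,4S,5S,11S; product of the key step) | CC(C)(C)[Si](C)(C)O[C@@H]1CC[C@H](C)[C@@]2(C)C=C([C@H](C)C(=O)OC)C(=O)C=C12 | intermediate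
21 | methyl (2S)-2-[(5R,8S,8aS)-5-hydroxy-8,8a-dimethyl-3-oxo-3,5,6,7,8,8a-hexahydronaphthalen-2-yl]propanoate | O[C@@H]1CC[C@H](C)[C@@]2(C)C=C([C@H](C)C(=O)OC)C(=O)C=C12 | intermediate
22 | angelic acid, (2Z)-2-methylbut-2-enoic acid | C/C=C(/C)C(=O)O | starting material
23 | angelic 2,4,6-trichlorobenzoic anhydride | C/C=C(/C)C(=O)OC(=O)c1c(Cl)cc(Cl)cc1Cl | intermediate (not isolated)
24 | methyl (2S)-2-[(5R,8S,8aS)-8,8a-dimethyl-5-{[(2Z)-2-methylbut-2-enoyl]oxy}-3-oxo-3,5,6,7,8,8a-hexahydronaphthalen-2-yl]propanoate (CNP0166395.1) | C/C=C(/C)C(=O)O[C@@H]1CC[C@H](C)[C@@]2(C)C=C([C@H](C)C(=O)OC)C(=O)C=C12 | target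

Total step count: 16
Longest linear sequence: 15 steps (steps 1–6 and 8–16, from 1); step 7 is a one-step side branch.

Steps most likely to fail

1. Step 14. The ring may close at C9 instead of C5, which would be followed by rearomatisation to a tetralin phenol. The chain may also add to the wrong face of C5, or the mesylate may be lost by elimination before the hindered C–C bond forms. The fallback blocks the competing carbon and sets out from 17. N-Bromosuccinimide (CH2Cl2, −20 °C) should brominate C9, the only free position activated by the hydroxyl group, to give the C9-bromo phenol acid mesylate F1. Two equivalents of KOtBu in t-BuOH–THF convert it to its dipotassium salt F2. Closure of this salt at C9 would have to build a bromine-bearing quaternary carbon with no rearomatisation as reward, so it should close at C5 to the potassium 9-bromo dienone carboxylate F3. Iodomethane in the same flask gives the 9-bromo dienone methyl ester F4. The vinylic bromide is then removed by palladium-catalysed formate reduction (Pd(OAc)2, PPh3, HCO2H, Bu3N, DMF, 60 °C), and the route is rejoined at 20.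

2. Step 16. Acylation of the axial C1 hydroxyl group, which sits next to the angular methyl group, may be slow, and prolonged heating may isomerise the Z acyl unit to the E (tiglate) form. The fallback builds the alkene after the ester bond and sets out from 21. Esterification with 2-[bis(2,2,2-trifluoroethoxy)phosphoryl]propanoic acid (DCC, DMAP cat., CH2Cl2, 0 °C → rt) gives the C1 phosphonopropanoate ester F5. A Still–Gennari olefination with acetaldehyde (KN(SiMe3)2, 18-crown-6, THF, −78 °C) then forms the Z-trisubstituted alkene at low temperature and arrives at 24.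

3. Step 8. Transmetalation of the hindered α-stannyl acrylate at the ortho-alkoxy aryl iodide may be slow, so cine substitution or polymerisation of the acrylate may compete. The fallback makes the alkene by condensation instead of coupling and sets out from 9. Palladium-catalysed coupling with the Reformatsky reagent BrZnCH2CO2Me (Pd(dba)2, P(t-Bu)3, THF, rt) gives the methyl arylacetate F6. Methylenation with paraformaldehyde (K2CO3, Bu4NI, toluene, 80 °C; aldol addition and loss of water) returns the route to 12.

Further compounds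
F1 | step 14 | (2S)-2-{3-bromo-4-[(1R,4R)-1-(tert-butyldimethylsilyloxy)-4-(methanesulfonyloxy)pentyl]-2-hydroxy-5-methylphenyl}propanoic acid | CC(C)(C)[Si](C)(C)O[C@@H](c1c(Br)c(O)c([C@H](C)C(=O)O)cc1C)CC[C@@H](C)OS(C)(=O)=O
F2 | step 14 | dipotassium phenoxide carboxylate of F1 | CC(C)(C)[Si](C)(C)O[C@@H](c1c(Br)c([O-])c([C@H](C)C(=O)[O-])cc1C)CC[C@@H](C)OS(C)(=O)=O.[K+].[K+]
F3 | step 14 | potassium (2S)-2-[(5R,8S,8aS)-4-bromo-5-(tert-butyldimethylsilyloxy)-8,8a-dimethyl-3-oxo-3,5,6,7,8,8a-hexahydronaphthalen-2-yl]propanoate | CC(C)(C)[Si](C)(C)O[C@@H]1CC[C@H](C)[C@@]2(C)C=C([C@H](C)C(=O)[O-])C(=O)C(Br)=C12.[K+]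
F4 | step 14 | methyl (2S)-2-[(5R,8S,8aS)-4-bromo-5-(tert-butyldimethylsilyloxy)-8,8a-dimethyl-3-oxo-3,5,6,7,8,8a-hexahydronaphthalen-2-yl]propanoate | CC(C)(C)[Si](C)(C)O[C@@H]1CC[C@H](C)[C@@]2(C)C=C([C@H](C)C(=O)OC)C(=O)C(Br)=C12
F5 | step 16 | methyl (2S)-2-[(5R,8S,8aS)-5-({2-[bis(2,2,2-trifluoroethoxy)phosphoryl]propanoyl}oxy)-8,8a-dimethyl-3-oxo-3,5,6,7,8,8a-hexahydronaphthalen-2-yl]propanoate (both epimers at the phosphonate carbon) | CC(C(=O)O[C@@H]1CC[C@H](C)[C@@]2(C)C=C([C@H](C)C(=O)OC)C(=O)C=C12)P(=O)(OCC(F)(F)F)OCC(F)(F)F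
F6 | step 8 | methyl {4-[(1R,4R)-4-acetoxy-1-(tert-butyldimethylsilyloxy)pentyl]-2-(benzyloxy)-5-methylphenyl}acetate | CC(C)(C)[Si](C)(C)O[C@@H](c1cc(OCc2ccccc2)c(CC(=O)OC)cc1C)CC[C@@H](C)OC(C)=O
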